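## Retrosynthetic overview

1. The target comes from one global acid hydrolysis of a bis-ester in which all four aldehydes are dimethyl acetals and the 1,3-diol is an acetonide; that bis-ester comes from double Yamaguchi esterification of one cyclopentane diol with two equivalents of one C9 acid.
2. The acid's E-enal arm is built by aldol addition to acetaldehyde and E1cB elimination on a mono-ester; its stereocentre is set in the key step, an intermolecular organocatalytic Michael addition of dimethyl malonate to (E)-5-silyloxypent-2-enal.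
3. The diol comes from reductive opening of a bicyclic γ-lactone (Mitsunobu lactonisation inverts the carbinol); the lactone comes from a keto acid made by Michael addition of nitromethane to a 2-methyl-4-substituted cyclopentenone, anti to the C4 group.
4. That enone comes from (1S,4R)-cis-4-acetoxycyclopent-2-en-1-ol by Pd-catalysed malonate substitution with retention, reduction, acetonide formation, oxidation and α-iodination/methylation.
5. Rings: the cyclopentane is bought in; the 1,3-dioxane (protecting ring) is formed first, then the temporary lactone bridge; the lactone is opened in the step after it forms and the dioxane in the last step.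

Assumption: (1S,4R)-cis-4-acetoxycyclopent-2-en-1-ol (commercial, made by enzymatic desymmetrisation of the meso-diacetate) is accepted as a starting material. The target was read from the SMILES as (3S,4E) in both acyl groups and, on the ring, S at the CH2O-bearing carbon and R at the methyl, O-acyl and CH(CH2OH)2 carbons.

## Fragment A: the acid (steps 1–12)

Step 1
Reactants: 1 but-3-en-1-ol
Product: 2 (but-3-en-1-yloxy)(tert-butyl)diphenylsilane
Conditions: TBDPSCl, imidazole, CH2Cl2, 0 °C → rt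
Reagents that add atoms: tert-butyl(chloro)diphenylsilane, CC(C)(C)[Si](Cl)(c1ccccc1)c1ccccc1
Why: Silylation of the primary alcohol masks the carbon that later becomes the carboxyl group through the base, hydride and mild-acid steps that follow.

Step 2
Reactants: 2 (but-3-en-1-yloxy)(tert-butyl)diphenylsilane; 3 (E)-but-2-enal
Product: 4 (E)-5-{[tert-butyl(diphenyl)silyl]oxy}pent-2-enal
Conditions: second-generation Grubbs catalyst RuCl2(=CHPh)(PCy3)(H2IMes) (3 mol %), 3 (5 equiv), CH2Cl2, 40 °C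
Reagents that add atoms: none
Why: Olefin cross-metathesis of a terminal alkene with an enal gives the E-enal selectively and is driven by loss of propene.

Step 3 (key step)
Reactants: 4 (E)-5-{[tert-butyl(diphenyl)silyl]oxy}pent-2-enal; 5 dimethyl malonate
Product: 6 dimethyl 2-[(3R)-5-{[tert-butyl(diphenyl)silyl]oxy}-1-oxopentan-3-yl]propanedioate
Conditions: (S)-2-{bis[3,5-bis(trifluoromethyl)phenyl][(trimethylsilyl)oxy]methyl}pyrrolidine (10 mol %), PhCO2H (10 mol %), EtOH, 0 °C → rt
Reagents that add atoms: none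
Why: Iminium-catalysed intermolecular Michael addition (Jørgensen–Hayashi type) in which the diaryl(silyloxy)methyl group blocks one face of the s-trans E-iminium ion, so malonate adds to the open face of C3 and sets the (3R) centre of 6, which becomes (3S) in the acid.

Step 4
Reactants: 6 dimethyl 2-[(3R)-5-{[tert-butyl(diphenyl)silyl]oxy}-1-oxopentan-3-yl]propanedioate
Product: 7 dimethyl 2-[(3R)-5-{[tert-butyl(diphenyl)silyl]oxy}-1,1-dimethoxypentan-3-yl]propanedioate
Conditions: HC(OMe)3, MeOH, PPTS (cat.), rt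
Reagents that add atoms: trimethyl orthoformate, COC(OC)OC; methanol, CO
Why: Acid-catalysed acetalisation stores the aldehyde (the later 2-oxoethyl arm) as a dimethyl acetal that is inert to LiCl/DMSO, LiN(iPr)2, iBu2AlH, MnO2 and fluoride.

Step 5
Reactants: 7 dimethyl 2-[(3R)-5-{[tert-butyl(diphenyl)silyl]oxy}-1,1-dimethoxypentan-3-yl]propanedioate
Product: 8 methyl (3R)-3-(2-{[tert-butyl(diphenyl)silyl]oxy}ethyl)-5,5-dimethoxypentanoate
Conditions: LiCl, H2O (2 equiv), DMSO, 150 °C
Reagents that add atoms: none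
Why: Krapcho dealkoxycarbonylation removes one ester under neutral conditions; the stereocentre is β to the ester and cannot epimerise.

Step 6
Reactants: 8 methyl (3R)-3-(2-{[tert-butyl(diphenyl)silyl]oxy}ethyl)-5,5-dimethoxypentanoate; 9 acetaldehyde
Product: 11 methyl (3R)-3-(2-{[tert-butyl(diphenyl)silyl]oxy}ethyl)-2-(1-hydroxyethyl)-5,5-dimethoxypentanoate (diastereomer mixture at C2 and the carbinol carbon), via lithium enolate 10 (not isolated)
Conditions: LiN(iPr)2 (commercial solution, 1.1 equiv), THF, −78 °C; 9 (3 equiv), −78 °C; AcOH quench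
Reagents that add atoms: none
Why: Directed intermolecular aldol addition of the ester lithium enolate to acetaldehyde; the two new centres are destroyed in step 7, so their configuration does not matter.

Step 7
Reactants: 11 methyl (3R)-3-(2-{[tert-butyl(diphenyl)silyl]oxy}ethyl)-2-(1-hydroxyethyl)-5,5-dimethoxypentanoate
Product: 13 methyl (2E)-2-[(3R)-5-{[tert-butyl(diphenyl)silyl]oxy}-1,1-dimethoxypentan-3-yl]but-2-enoate, via mesylate 12 (not isolated)
Conditions: MsCl, Et3N, CH2Cl2, 0 °C; then DBU, rt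
Reagents that add atoms: none
Why: Mesylation followed by E1cB elimination through the ester enolate gives the thermodynamically preferred tiglate-type E-alkene (methyl trans to the ester); a minor Z isomer is removed by chromatography.

Step 8
Reactants: 13 methyl (2E)-2-[(3R)-5-{[tert-butyl(diphenyl)silyl]oxy}-1,1-dimethoxypentan-3-yl]but-2-enoate
Product: 14 (2E)-2-[(3R)-5-{[tert-butyl(diphenyl)silyl]oxy}-1,1-dimethoxypentan-3-yl]but-2-en-1-ol
Conditions: iBu2AlH (2.5 equiv), CH2Cl2, −78 °C; aq. potassium sodium tartrate work-up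
Reagents that add atoms: none
Why: 1,2-Reduction of the conjugated ester to the allylic alcohol leaves the acetal, the silyl ether and the alkene geometry unchanged.

Step 9
Reactants: 14 (2E)-2-[(3R)-5-{[tert-butyl(diphenyl)silyl]oxy}-1,1-dimethoxypentan-3-yl]but-2-en-1-ol
Product: 15 (2E)-2-[(3R)-5-{[tert-butyl(diphenyl)silyl]oxy}-1,1-dimethoxypentan-3-yl]but-2-enal
Conditions: MnO2 (excess), CH2Cl2, rt
Reagents that add atoms: none
Why: Chemoselective allylic oxidation gives the E-enal, which is also the thermodynamically favoured geometry.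

Step 10
Reactants: 15 (2E)-2-[(3R)-5-{[tert-butyl(diphenyl)silyl]oxy}-1,1-dimethoxypentan-3-yl]but-2-enal
Product: 16 tert-butyl{[(3R,4E)-4-(dimethoxymethyl)-3-(2,2-dimethoxyethyl)hex-4-en-1-yl]oxy}diphenylsilane
Conditions: HC(OMe)3, MeOH, PPTS (cat.), 0 °C → rt; Et3N quench
Reagents that add atoms: trimethyl orthoformate, COC(OC)OC; methanol, CO
Why: Acetalisation of the α-branched enal (1,4-addition of methanol is disfavoured by the α-substituent) protects it before the alcohol is oxidised to the acid.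

Step 11
Reactants: 16 tert-butyl{[(3R,4E)-4-(dimethoxymethyl)-3-(2,2-dimethoxyethyl)hex-4-en-1-yl]oxy}diphenylsilane
Product: 17 (3R,4E)-4-(dimethoxymethyl)-3-(2,2-dimethoxyethyl)hex-4-en-1-ol
Conditions: nBu4NF, THF, 0 °C → rt
Reagents that add atoms: none
Why: Fluoride cleaves only the Si–O bond; both acetals are stable to these non-acidic conditions.

Step 12
Reactants: 17 (3R,4E)-4-(dimethoxymethyl)-3-(2,2-dimethoxyethyl)hex-4-en-1-ol
Product: 19 (3S,4E)-4-(dimethoxymethyl)-3-(2,2-dimethoxyethyl)hex-4-enoic acid, via aldehyde 18 (not isolated)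
Conditions: (nPr4N)RuO4 (10 mol %), N-methylmorpholine N-oxide monohydrate (10 equiv), MeCN, rt; work-up at pH 5, acid kept as its Et3NH+ salt
Reagents that add atoms: water, O (from the N-oxide hydrate)
Why: Ley–Griffith oxidation with the N-oxide hydrate carries the alcohol through the aldehyde hydrate to the acid without acid, so both acetals and the trisubstituted alkene survive; the descriptor changes from R to S only through CIP priorities.

## Fragment B: the cyclopentane diol (steps 13–23)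

Step 13
Reactants: 20 (1S,4R)-cis-4-acetoxycyclopent-2-en-1-ol; 5 dimethyl malonate
Product: 21 dimethyl 2-[(1R,4S)-4-hydroxycyclopent-2-en-1-yl]propanedioate (malonate cis to OH)
Conditions: NaH, 5 (1.5 equiv), THF, 0 °C; then 20, Pd(PPh3)4 (3 mol %), THF, rt → 50 °C
Reagents that add atoms: none
Why: Tsuji–Trost allylic alkylation in which ionisation and malonate attack both occur anti to palladium (net retention) at the allyl terminus remote from the hydroxyl, fixing the ring carbon that will carry CH(CH2OH)2.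

Step 14
Reactants: 21 dimethyl 2-[(1R,4S)-4-hydroxycyclopent-2-en-1-yl]propanedioate
Product: 22 2-[(1R,4S)-4-hydroxycyclopent-2-en-1-yl]propane-1,3-diol
Conditions: LiAlH4 (excess; inverse addition), THF, 0 °C → reflux; Fieser work-up
Reagents that add atoms: none
Why: Hydride reduction of both esters gives the 1,3-diol; the stereocentres are not involved.

Step 15
Reactants: 22 2-[(1R,4S)-4-hydroxycyclopent-2-en-1-yl]propane-1,3-diol
Product: 23 (1S,4R)-4-(2,2-dimethyl-1,3-dioxan-5-yl)cyclopent-2-en-1-ol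
Conditions: 2,2-dimethoxypropane, PPTS (cat.), acetone, rt
Reagents that add atoms: 2,2-dimethoxypropane, COC(C)(C)OC
Why: Only the 1,3-diol can close to a six-membered acetonide; the isolated allylic hydroxyl stays free.

Step 16
Reactants: 23 (1S,4R)-4-(2,2-dimethyl-1,3-dioxan-5-yl)cyclopent-2-en-1-ol
Product: 24 (4R)-4-(2,2-dimethyl-1,3-dioxan-5-yl)cyclopent-2-en-1-one
Conditions: MnO2 (excess), CH2Cl2, rt
Reagents that add atoms: none
Why: Allylic oxidation gives the enone needed for the two conjugate-type C–C bond formations; the carbinol centre is given up here and re-set in steps 21 and 22, while C4 is untouched.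

Step 17
Reactants: 24 (4R)-4-(2,2-dimethyl-1,3-dioxan-5-yl)cyclopent-2-en-1-one
Product: 25 (4S)-4-(2,2-dimethyl-1,3-dioxan-5-yl)-2-iodocyclopent-2-en-1-one (same spatial arrangement; the descriptor changes because of iodine)
Conditions: I2, pyridine, CH2Cl2, rt
Reagents that add atoms: iodine, II
Why: Johnson α-iodination of the enone (pyridine conjugate addition, iodination, elimination) functionalises only the α-carbon.

Step 18
Reactants: 25 (4S)-4-(2,2-dimethyl-1,3-dioxan-5-yl)-2-iodocyclopent-2-en-1-one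
Product: 26 (4R)-4-(2,2-dimethyl-1,3-dioxan-5-yl)-2-methylcyclopent-2-en-1-one
Conditions: MeZnCl (commercial solution, 1.5 equiv), Pd(dba)2 (5 mol %), tri(2-furyl)phosphine (10 mol %), THF/DMF, rt
Reagents that add atoms: methylzinc chloride, C[Zn]Cl
Why: Negishi cross-coupling puts the ring methyl on the sp2 α-carbon under base-free conditions that cannot epimerise C4.

Step 19
Reactants: 26 (4R)-4-(2,2-dimethyl-1,3-dioxan-5-yl)-2-methylcyclopent-2-en-1-one; 27 nitromethane
Product: 28 (2R,3S,4R)-4-(2,2-dimethyl-1,3-dioxan-5-yl)-2-methyl-3-(nitromethyl)cyclopentan-1-one (all-trans)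
Conditions: 27 (10 equiv), DBU (0.5 equiv), MeCN, 0 °C → rt
Reagents that add atoms: none
Why: Intermolecular Michael addition of the nitronate to C3 anti to the C4 dioxanyl group, after which the base equilibrates C2 so that the methyl ends trans to the nitromethyl group.

Step 20
Reactants: 28 (2R,3S,4R)-4-(2,2-dimethyl-1,3-dioxan-5-yl)-2-methyl-3-(nitromethyl)cyclopentan-1-one
Product: 29 (1S,2R,5S)-5-(2,2-dimethyl-1,3-dioxan-5-yl)-2-methyl-3-oxocyclopentane-1-carboxylic acid
Conditions: NaNO2 (3 equiv), AcOH (10 equiv), DMSO, 35 °C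
Reagents that add atoms: sodium nitrite, [Na+].[O-]N=O; water, O
Why: Nef-type oxidation of the primary nitroalkane to the carboxylic acid through the nitrolic acid, mild enough for the acetonide and without change at the ring centres.

Step 21
Reactants: 29 (1S,2R,5S)-5-(2,2-dimethyl-1,3-dioxan-5-yl)-2-methyl-3-oxocyclopentane-1-carboxylic acid
Product: 30 (1S,2R,3S,5S)-5-(2,2-dimethyl-1,3-dioxan-5-yl)-3-hydroxy-2-methylcyclopentane-1-carboxylic acid (OH cis to CH3 and trans to CO2H)
Conditions: LiBH(s-Bu)3 (3 equiv), THF, −78 °C; aq. NH4Cl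
Reagents that add atoms: none
Why: The bulky hydride attacks the ketone anti to the adjacent methyl and gives the alcohol cis to CH3; any epimeric cis-hydroxy acid simply closes to the same lactone, so both converge.

Step 22
Reactants: 30 (1S,2R,3S,5S)-5-(2,2-dimethyl-1,3-dioxan-5-yl)-3-hydroxy-2-methylcyclopentane-1-carboxylic acid
Product: 31 (1R,4S,5S,7R)-5-(2,2-dimethyl-1,3-dioxan-5-yl)-7-methyl-2-oxabicyclo[2.2.1]heptan-3-one
Conditions: PPh3, DIAD, THF (0.02 M), 0 °C → rt
Reagents that add atoms: none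
Why: Intramolecular Mitsunobu reaction in which the carboxylate displaces the activated hydroxyl with inversion (the carbocyclic analogue of the hydroxyproline lactone), setting the O-bearing carbon as in the target.

Step 23
Reactants: 31 (1R,4S,5S,7R)-5-(2,2-dimethyl-1,3-dioxan-5-yl)-7-methyl-2-oxabicyclo[2.2.1]heptan-3-one
Product: 32 (1R,2R,3S,4R)-4-(2,2-dimethyl-1,3-dioxan-5-yl)-3-(hydroxymethyl)-2-methylcyclopentan-1-ol
Conditions: LiAlH4, THF, 0 °C; Fieser work-up
Reagents that add atoms: none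
Why: Reductive opening of the lactone releases the primary and the secondary alcohol with all four ring centres in place.

## Union and release (steps 24–25)

Step 24
Reactants: 32 (1R,2R,3S,4R)-4-(2,2-dimethyl-1,3-dioxan-5-yl)-3-(hydroxymethyl)-2-methylcyclopentan-1-ol; 19 (3S,4E)-4-(dimethoxymethyl)-3-(2,2-dimethoxyethyl)hex-4-enoic acid
Product: 34 bis-ester of 32 (at the CH2OH and the ring OH) with two molecules of 19, acetonide and all four dimethyl acetals intact, via mixed anhydride 33 (not isolated)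
Conditions: 19 (2.6 equiv), 2,4,6-trichlorobenzoyl chloride, Et3N, THF, rt; then 32, DMAP, toluene, rt → 40 °C
Reagents that add atoms: none
Why: Yamaguchi esterification acylates both the primary and the hindered secondary hydroxyl with the same acid under basic conditions that keep every acetal and stereocentre intact.

Step 25
Reactants: 34 bis-ester with acetonide and four dimethyl acetals
Product: 35 [(1S,2R,3R,5R)-5-(1,3-dihydroxypropan-2-yl)-3-{[(3S,4E)-4-formyl-3-(2-oxoethyl)hex-4-enoyl]oxy}-2-methylcyclopentyl]methyl (3S,4E)-4-formyl-3-(2-oxoethyl)hex-4-enoate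
Conditions: AcOH/H2O/THF (3:1:1), rt → 35 °C
Reagents that add atoms: water, O
Why: Mild aqueous acid hydrolyses the four dimethyl acetals and the acetonide in one operation, while the esters and the thermodynamically preferred E-enals survive and no stereocentre is touched.

## Compound list

1 | but-3-en-1-ol | C=CCCO | starting material
2 | (but-3-en-1-yloxy)(tert-butyl)diphenylsilane | C=CCCO[Si](c1ccccc1)(c1ccccc1)C(C)(C)C | intermediate
3 | (E)-but-2-enal | C/C=C/C=O | starting material
4 | (E)-5-{[tert-butyl(diphenyl)silyl]oxy}pent-2-enal | O=C/C=C/CCO[Si](c1ccccc1)(c1ccccc1)C(C)(C)C | intermediate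
5 | dimethyl malonate | COC(=O)CC(=O)OC | starting material
6 | dimethyl 2-[(3R)-5-{[tert-butyl(diphenyl)silyl]oxy}-1-oxopentan-3-yl]propanedioate | COC(=O)C(C(=O)OC)[C@@H](CC=O)CCO[Si](c1ccccc1)(c1ccccc1)C(C)(C)C | intermediate
7 | dimethyl 2-[(3R)-5-{[tert-butyl(diphenyl)silyl]oxy}-1,1-dimethoxypentan-3-yl]propanedioate | COC(=O)C(C(=O)OC)[C@@H](CC(OC)OC)CCO[Si](c1ccccc1)(c1ccccc1)C(C)(C)C | intermediate
8 | methyl (3R)-3-(2-{[tert-butyl(diphenyl)silyl]oxy}ethyl)-5,5-dimethoxypentanoate | COC(=O)C[C@@H](CC(OC)OC)CCO[Si](c1ccccc1)(c1ccccc1)C(C)(C)C | intermediate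
9 | acetaldehyde | CC=O | starting material
10 | lithium enolate of 8 | [Li]OC(OC)=C[C@@H](CC(OC)OC)CCO[Si](c1ccccc1)(c1ccccc1)C(C)(C)C | intermediate
11 | methyl (3R)-3-(2-{[tert-butyl(diphenyl)silyl]oxy}ethyl)-2-(1-hydroxyethyl)-5,5-dimethoxypentanoate (diastereomer mixture) | COC(=O)C(C(C)O)[C@@H](CC(OC)OC)CCO[Si](c1ccccc1)(c1ccccc1)C(C)(C)C | intermediate
12 | methyl (3R)-3-(2-{[tert-butyl(diphenyl)silyl]oxy}ethyl)-5,5-dimethoxy-2-[1-(methylsulfonyloxy)ethyl]pentanoate | COC(=O)C(C(C)OS(C)(=O)=O)[C@@H](CC(OC)OC)CCO[Si](c1ccccc1)(c1ccccc1)C(C)(C)C | intermediate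
13 | methyl (2E)-2-[(3R)-5-{[tert-butyl(diphenyl)silyl]oxy}-1,1-dimethoxypentan-3-yl]but-2-enoate | C/C=C(/C(=O)OC)[C@@H](CC(OC)OC)CCO[Si](c1ccccc1)(c1ccccc1)C(C)(C)C | intermediate
14 | (2E)-2-[(3R)-5-{[tert-butyl(diphenyl)silyl]oxy}-1,1-dimethoxypentan-3-yl]but-2-en-1-ol | C/C=C(/CO)[C@@H](CC(OC)OC)CCO[Si](c1ccccc1)(c1ccccc1)C(C)(C)C | intermediate
15 | (2E)-2-[(3R)-5-{[tert-butyl(diphenyl)silyl]oxy}-1,1-dimethoxypentan-3-yl]but-2-enal | C/C=C(/C=O)[C@@H](CC(OC)OC)CCO[Si](c1ccccc1)(c1ccccc1)C(C)(C)C | intermediate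
16 | tert-butyl{[(3R,4E)-4-(dimethoxymethyl)-3-(2,2-dimethoxyethyl)hex-4-en-1-yl]oxy}diphenylsilane | C/C=C(/C(OC)OC)[C@@H](CC(OC)OC)CCO[Si](c1ccccc1)(c1ccccc1)C(C)(C)C | intermediate
17 | (3R,4E)-4-(dimethoxymethyl)-3-(2,2-dimethoxyethyl)hex-4-en-1-ol | C/C=C(/C(OC)OC)[C@@H](CC(OC)OC)CCO | intermediate
18 | (3R,4E)-4-(dimethoxymethyl)-3-(2,2-dimethoxyethyl)hex-4-enal | C/C=C(/C(OC)OC)[C@@H](CC(OC)OC)CC=O | intermediate
19 | (3S,4E)-4-(dimethoxymethyl)-3-(2,2-dimethoxyethyl)hex-4-enoic acid | C/C=C(/C(OC)OC)[C@@H](CC(OC)OC)CC(=O)O | intermediate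
20 | (1S,4R)-cis-4-acetoxycyclopent-2-en-1-ol | C1=C[C@@H](O)C[C@H]1OC(C)=O | starting material
21 | dimethyl 2-[(1R,4S)-4-hydroxycyclopent-2-en-1-yl]propanedioate | C1=C[C@@H](O)C[C@H]1C(C(=O)OC)C(=O)OC | intermediate
22 | 2-[(1R,4S)-4-hydroxycyclopent-2-en-1-yl]propane-1,3-diol | C1=C[C@@H](O)C[C@H]1C(CO)CO | intermediate
23 | (1S,4R)-4-(2,2-dimethyl-1,3-dioxan-5-yl)cyclopent-2-en-1-ol | C1=C[C@@H](O)C[C@H]1C2COC(C)(C)OC2 | intermediate
24 | (4R)-4-(2,2-dimethyl-1,3-dioxan-5-yl)cyclopent-2-en-1-one | C1=CC(=O)C[C@H]1C2COC(C)(C)OC2 | intermediate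
25 | (4S)-4-(2,2-dimethyl-1,3-dioxan-5-yl)-2-iodocyclopent-2-en-1-one | C1=C(I)C(=O)C[C@H]1C2COC(C)(C)OC2 | intermediate
26 | (4R)-4-(2,2-dimethyl-1,3-dioxan-5-yl)-2-methylcyclopent-2-en-1-one | C1=C(C)C(=O)C[C@H]1C2COC(C)(C)OC2 | intermediate
27 | nitromethane | C[N+](=O)[O-] | starting material
28 | (2R,3S,4R)-4-(2,2-dimethyl-1,3-dioxan-5-yl)-2-methyl-3-(nitromethyl)cyclopentan-1-one | [O-][N+](=O)C[C@@H]1[C@@H](C)C(=O)C[C@H]1C2COC(C)(C)OC2 | intermediate
29 | (1S,2R,5S)-5-(2,2-dimethyl-1,3-dioxan-5-yl)-2-methyl-3-oxocyclopentane-1-carboxylic acid | OC(=O)[C@@H]1[C@@H](C)C(=O)C[C@H]1C2COC(C)(C)OC2 | intermediate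
30 | (1S,2R,3S,5S)-5-(2,2-dimethyl-1,3-dioxan-5-yl)-3-hydroxy-2-methylcyclopentane-1-carboxylic acid | OC(=O)[C@@H]1[C@@H](C)[C@@H](O)C[C@H]1C2COC(C)(C)OC2 | intermediate
31 | (1R,4S,5S,7R)-5-(2,2-dimethyl-1,3-dioxan-5-yl)-7-methyl-2-oxabicyclo[2.2.1]heptan-3-one | O=C3[C@@H]1[C@@H](C)[C@H](O3)C[C@H]1C2COC(C)(C)OC2 | intermediate
32 | (1R,2R,3S,4R)-4-(2,2-dimethyl-1,3-dioxan-5-yl)-3-(hydroxymethyl)-2-methylcyclopentan-1-ol | OC[C@@H]1[C@@H](C)[C@H](O)C[C@H]1C2COC(C)(C)OC2 | intermediate
33 | (3S,4E)-4-(dimethoxymethyl)-3-(2,2-dimethoxyethyl)hex-4-enoic 2,4,6-trichlorobenzoic anhydride | C/C=C(/C(OC)OC)[C@@H](CC(OC)OC)CC(=O)OC(=O)c1c(Cl)cc(Cl)cc1Cl | intermediate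
34 | [(1S,2R,3R,5R)-5-(2,2-dimethyl-1,3-dioxan-5-yl)-3-{[(3S,4E)-4-(dimethoxymethyl)-3-(2,2-dimethoxyethyl)hex-4-enoyl]oxy}-2-methylcyclopentyl]methyl (3S,4E)-4-(dimethoxymethyl)-3-(2,2-dimethoxyethyl)hex-4-enoate | C/C=C(/C(OC)OC)[C@@H](CC(OC)OC)CC(=O)OC[C@@H]1[C@@H](C)[C@H](OC(=O)C[C@H](CC(OC)OC)/C(C(OC)OC)=C\C)C[C@H]1C2COC(C)(C)OC2 | intermediate
35 | [(1S,2R,3R,5R)-5-(1,3-dihydroxypropan-2-yl)-3-{[(3S,4E)-4-formyl-3-(2-oxoethyl)hex-4-enoyl]oxy}-2-methylcyclopentyl]methyl (3S,4E)-4-formyl-3-(2-oxoethyl)hex-4-enoate | C/C=C(/C=O)[C@@H](CC=O)CC(=O)OC[C@@H]1[C@@H](C)[C@H](OC(=O)C[C@H](CC=O)/C(C=O)=C\C)C[C@H]1C(CO)CO | target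

## Step count and risks

Total step count: 25 (12 for the acid, 11 for the diol, 2 for union and release).
Longest linear sequence: 14 steps (steps 1–12, then 24 and 25).

Three steps most likely to fail:

Step 19 (nitromethane Michael addition). The β-carbon of 26 is flanked by the α-methyl and the branched C4 substituent, so addition may be slow, and prolonged amine base could erode C4 through the dienolate. The fallback sets out from 26 and replaces the nitronate by a silicon-masked hydroxymethyl nucleophile. Copper-catalysed 1,4-addition of [(isopropoxy)dimethylsilyl]methylmagnesium chloride (CuBr·SMe2 cat., THF, −40 °C, NH4Cl quench) gives, again anti to C4 and trans at C2, (2R,3S,4S)-4-(2,2-dimethyl-1,3-dioxan-5-yl)-3-{[dimethyl(propan-2-yloxy)silyl]methyl}-2-methylcyclopentan-1-one F1. Tamao oxidation (H2O2, KF, KHCO3, THF/MeOH) gives (2R,3S,4R)-4-(2,2-dimethyl-1,3-dioxan-5-yl)-3-(hydroxymethyl)-2-methylcyclopentan-1-one F2. Oxidation of the primary alcohol with (nPr4N)RuO4 and N-methylmorpholine N-oxide hydrate gives keto acid 29, where the route resumes; this also bypasses step 20.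

Step 22 (Mitsunobu lactonisation). Closing the strained 2-oxabicyclo[2.2.1]heptanone may lose out to elimination or oligomerisation. The fallback sets out from 30 and inverts the carbinol intermolecularly. Me3SiCHN2 in toluene/MeOH gives methyl (1S,2R,3S,5S)-5-(2,2-dimethyl-1,3-dioxan-5-yl)-3-hydroxy-2-methylcyclopentane-1-carboxylate F3. Mitsunobu reaction with benzoic acid (PPh3, DIAD, toluene) gives methyl (1S,2R,3R,5S)-3-(benzoyloxy)-5-(2,2-dimethyl-1,3-dioxan-5-yl)-2-methylcyclopentane-1-carboxylate F4. LiAlH4 then reduces both esters to diol 32, where the route resumes; step 23 is skipped.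

Step 25 (global unmasking). Four aldehydes and a free 1,3-diol are released together in acid, which invites aldol-type decomposition or intramolecular acetal formation. The fallback sets out from 34 and unmasks in two stages of different type. Acetonide methanolysis (PPTS, MeOH, rt), under which the dimethyl acetals are inert, gives the diol [(1S,2R,3R,5R)-5-(1,3-dihydroxypropan-2-yl)-3-{[(3S,4E)-4-(dimethoxymethyl)-3-(2,2-dimethoxyethyl)hex-4-enoyl]oxy}-2-methylcyclopentyl]methyl (3S,4E)-4-(dimethoxymethyl)-3-(2,2-dimethoxyethyl)hex-4-enoate F5. The aldehydes are then released last under heterogeneous, nearly neutral conditions (oxalic acid on wet SiO2, CH2Cl2, rt) to give 35.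

## Further compounds

F1 | step 19 | (2R,3S,4S)-4-(2,2-dimethyl-1,3-dioxan-5-yl)-3-{[dimethyl(propan-2-yloxy)silyl]methyl}-2-methylcyclopentan-1-one | CC(C)O[Si](C)(C)C[C@@H]1[C@@H](C)C(=O)C[C@H]1C2COC(C)(C)OC2
F2 | step 19 | (2R,3S,4R)-4-(2,2-dimethyl-1,3-dioxan-5-yl)-3-(hydroxymethyl)-2-methylcyclopentan-1-one | OC[C@@H]1[C@@H](C)C(=O)C[C@H]1C2COC(C)(C)OC2
F3 | step 22 | methyl (1S,2R,3S,5S)-5-(2,2-dimethyl-1,3-dioxan-5-yl)-3-hydroxy-2-methylcyclopentane-1-carboxylate | COC(=O)[C@@H]1[C@@H](C)[C@@H](O)C[C@H]1C2COC(C)(C)OC2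
F4 | step 22 | methyl (1S,2R,3R,5S)-3-(benzoyloxy)-5-(2,2-dimethyl-1,3-dioxan-5-yl)-2-methylcyclopentane-1-carboxylate | COC(=O)[C@@H]1[C@@H](C)[C@H](OC(=O)c3ccccc3)C[C@H]1C2COC(C)(C)OC2
F5 | step 25 | [(1S,2R,3R,5R)-5-(1,3-dihydroxypropan-2-yl)-3-{[(3S,4E)-4-(dimethoxymethyl)-3-(2,2-dimethoxyethyl)hex-4-enoyl]oxy}-2-methylcyclopentyl]methyl (3S,4E)-4-(dimethoxymethyl)-3-(2,2-dimethoxyethyl)hex-4-enoate | C/C=C(/C(OC)OC)[C@@H](CC(OC)OC)CC(=O)OC[C@@H]1[C@@H](C)[C@H](OC(=O)C[C@H](CC(OC)OC)/C(C(OC)OC)=C\C)C[C@H]1C(CO)CO
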